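**Plan**

- Locants: rings D and E use chromone numbering (O1, C2, C3, C4=O, C4a, C5–C8, C8a). Ring F is the saturated pyran on C7–O and C8, ring C the furan, ring A the chromene pyran. Ring B has C1' (on C3), C2' (furan O), C3' and C4' (shared with ring A), C5' (OH) and C6' (H).
- Retrosynthesis: the two phenol protecting groups are removed last. Before that the cuts are, in order, the furan bond C3–C1', ring A (C3'–C and C4'–O–C), the ether bond C2–O(C2'), ring D (O1–C2 and C2–C3) and ring F.
- Forward: ring F (propargyl ether Claisen, then hydrogenation), ring D (CS2 annulation to a 2-methylsulfanylchromone, then sulfone), ether link to the ring B phenol, ring A (second Claisen), ring C (palladium), double dealkylation.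
- Enabling feature: C3 is the β-carbon of the vinylogous carbonate O1–C2(OAr)=C3–C4=O, and C1' is the only unsubstituted carbon ortho to the oxygen on C2'. Both are nucleophilic C–H carbons held by the C2–O–C2' bridge, so one palladium can reach both; C3' is blocked by ring A.
- Stereochemistry: the target has no stereocentre, so nothing has to be set.

Key step: step 12

Remark: systematic names of the chromones use pyrano[2,3-f]chromene numbering (gem-dimethyl carbon C8, saturated carbons C9 and C10; C2 to C5 coincide with the chromone locants), and the site selectivity of step 2 is assumed to follow the chelated 2-hydroxy ketone.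

**Route**

Step 1
Reactants: 1 1-(2,4-dihydroxy-6-methoxyphenyl)ethan-1-one; 2 3-chloro-3-methylbut-1-yne
Product: 3 1-{2-hydroxy-6-methoxy-4-[(2-methylbut-3-yn-2-yl)oxy]phenyl}ethan-1-one
Conditions: K2CO3, KI (cat.), CuI (cat.), acetone, reflux
Reagents that add atoms: none
Why: Base-mediated, copper-assisted O-alkylation with the tertiary propargylic chloride takes the free hydroxyl para to the acetyl group, because the ortho hydroxyl is held in a hydrogen bond to the ketone and is much less nucleophilic.

Step 2
Reactants: 3 1-{2-hydroxy-6-methoxy-4-[(2-methylbut-3-yn-2-yl)oxy]phenyl}ethan-1-one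
Product: 5 1-(5-hydroxy-7-methoxy-2,2-dimethyl-2H-chromen-6-yl)ethan-1-one, via 3-allenyl resorcinol ketone 4 (not isolated)
Conditions: N,N-diethylaniline, 190 °C, argon
Reagents that add atoms: none
Why: Aryl propargyl ether Claisen rearrangement: the [3,3] shift should go to the ring carbon between the two oxygen-bearing carbons, whose bond to the ether carbon has the higher double-bond character in the chelated 2-hydroxyaryl ketone (the behaviour of resacetophenone ethers), and enolisation, 1,5-hydrogen shift and 6π oxa-electrocyclisation then close the chromene on the free, non-chelated oxygen.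

Step 3
Reactants: 5 1-(5-hydroxy-7-methoxy-2,2-dimethyl-2H-chromen-6-yl)ethan-1-one
Product: 6 1-(5-hydroxy-7-methoxy-2,2-dimethyl-3,4-dihydro-2H-chromen-6-yl)ethan-1-one
Conditions: H2 (1 atm), Pd/C, EtOAc, rt
Reagents that add atoms: none
Why: Catalytic hydrogenation saturates the styrene-type chromene double bond, while the hydrogen-bonded aryl ketone and the aryl ethers are not reduced under these mild conditions.

Step 4
Reactants: 6 1-(5-hydroxy-7-methoxy-2,2-dimethyl-3,4-dihydro-2H-chromen-6-yl)ethan-1-one
Product: 7 4-hydroxy-5-methoxy-8,8-dimethyl-9,10-dihydro-2H,8H-pyrano[2,3-f]chromene-2-thione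
Conditions: CS2, KOtBu (3.2 equiv), THF, 0 °C to rt; then aq. HCl
Reagents that add atoms: carbon disulfide, S=C=S
Why: Claisen-type condensation of the ketone enolate with CS2 gives a β-oxodithiocarboxylate whose thiocarbonyl carbon is attacked by the neighbouring phenoxide with loss of hydrosulfide, the standard annulation of 2-hydroxyacetophenones to 4-hydroxy-2H-chromene-2-thiones; only one hydroxyl is ortho to the acetyl group, so ring D can close in one sense only.

Step 5
Reactants: 7 4-hydroxy-5-methoxy-8,8-dimethyl-9,10-dihydro-2H,8H-pyrano[2,3-f]chromene-2-thione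
Product: 8 5-methoxy-8,8-dimethyl-2-(methylsulfanyl)-9,10-dihydro-4H,8H-pyrano[2,3-f]chromen-4-one
Conditions: MeI, K2CO3, acetone, rt
Reagents that add atoms: iodomethane, CI
Why: S-Alkylation of the ambident thioxo enolate at its soft sulfur end fixes the 4-pyranone tautomer and gives the 2-(methylsulfanyl)chromone.

Step 6
Reactants: 8 5-methoxy-8,8-dimethyl-2-(methylsulfanyl)-9,10-dihydro-4H,8H-pyrano[2,3-f]chromen-4-one
Product: 9 2-(methanesulfonyl)-5-methoxy-8,8-dimethyl-9,10-dihydro-4H,8H-pyrano[2,3-f]chromen-4-one
Conditions: mCPBA (2.2 equiv), CH2Cl2, 0 °C to rt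
Reagents that add atoms: 3-chloroperoxybenzoic acid (mCPBA), O=C(OO)c1cccc(Cl)c1
Why: Peracid oxidation of the sulfide to the sulfone, which leaves the electron-poor C2=C3 bond alone and makes C2 a good acceptor for addition–elimination.

Step 7
Reactants: 10 3,4-dihydroxybenzaldehyde
Product: 11 4-(benzyloxy)-3-hydroxybenzaldehyde
Conditions: BnBr (1.0 equiv), NaHCO3, NaI (cat.), DMF, 40 °C
Reagents that add atoms: benzyl bromide, BrCc1ccccc1
Why: Williamson etherification under weak base is selective for the hydroxyl para to the formyl group, the more acidic of the two, so only the 4-oxygen is benzylated.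

Step 8
Reactants: 11 4-(benzyloxy)-3-hydroxybenzaldehyde; 2 3-chloro-3-methylbut-1-yne
Product: 12 4-(benzyloxy)-3-[(2-methylbut-3-yn-2-yl)oxy]benzaldehyde
Conditions: K2CO3, KI (cat.), CuI (cat.), DMF, 60 °C
Reagents that add atoms: none
Why: The remaining phenol is O-alkylated by the tertiary propargylic chloride under base and copper assistance, the usual preparation of aryl 1,1-dimethylpropargyl ethers.

Step 9
Reactants: 12 4-(benzyloxy)-3-[(2-methylbut-3-yn-2-yl)oxy]benzaldehyde
Product: 14 4-(benzyloxy)-3-[(2-methylbut-3-yn-2-yl)oxy]phenol, via aryl formate 13 (not isolated)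
Conditions: mCPBA, CH2Cl2, 0 °C to rt; aq. NaHCO3 wash; K2CO3 (cat.), MeOH, rt
Reagents that add atoms: 3-chloroperoxybenzoic acid (mCPBA), O=C(OO)c1cccc(Cl)c1
Why: Baeyer–Villiger (Dakin-type) oxidation, in which the electron-rich aryl group (para to the benzyloxy oxygen) migrates to give the aryl formate, followed by mild methanolysis to the phenol; the terminal alkyne and the benzyl ether are inert to the peracid.

Step 10
Reactants: 9 2-(methanesulfonyl)-5-methoxy-8,8-dimethyl-9,10-dihydro-4H,8H-pyrano[2,3-f]chromen-4-one; 14 4-(benzyloxy)-3-[(2-methylbut-3-yn-2-yl)oxy]phenol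
Product: 15 2-{4-(benzyloxy)-3-[(2-methylbut-3-yn-2-yl)oxy]phenoxy}-5-methoxy-8,8-dimethyl-9,10-dihydro-4H,8H-pyrano[2,3-f]chromen-4-one
Conditions: K2CO3, DMF, rt, argon
Reagents that add atoms: none
Why: Nucleophilic vinylic substitution by addition–elimination: the phenoxide adds to C2, the carbon β to the chromone carbonyl, and methanesulfinate leaves, as is known for 2-sulfonylchromones with O-, N- and S-nucleophiles.

Step 11
Reactants: 15 2-{4-(benzyloxy)-3-[(2-methylbut-3-yn-2-yl)oxy]phenoxy}-5-methoxy-8,8-dimethyl-9,10-dihydro-4H,8H-pyrano[2,3-f]chromen-4-one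
Product: 17 2-{[8-(benzyloxy)-2,2-dimethyl-2H-chromen-5-yl]oxy}-5-methoxy-8,8-dimethyl-9,10-dihydro-4H,8H-pyrano[2,3-f]chromen-4-one, via allenylphenol ether 16 (not isolated)
Conditions: N,N-diethylaniline, 185 °C, argon
Reagents that add atoms: none
Why: Second aryl propargyl ether Claisen rearrangement: only one ortho carbon of the propargyl ether is free (the other carries the benzyloxy group), and since the neighbouring oxygen is already tied to the chromone, the phenol set free by the [3,3] shift is the only hydroxyl that can close the chromene by 1,5-hydrogen shift and 6π oxa-electrocyclisation, so ring A forms in one orientation.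

Step 12
Reactants: 17 2-{[8-(benzyloxy)-2,2-dimethyl-2H-chromen-5-yl]oxy}-5-methoxy-8,8-dimethyl-9,10-dihydro-4H,8H-pyrano[2,3-f]chromen-4-one
Product: 18 5-O-methyl-5'-O-benzylformosanatin D (rings A to F complete; OMe on C5, OBn on C5')
Conditions: Pd(OAc)2 (10 mol %), AgOAc (2.5 equiv), PivOH, 110 °C, argon
Reagents that add atoms: none
Why: C3 is the β-carbon of a vinylogous carbonate and should be palladated electrophilically by Pd(OAc)2 in pivalic acid; carboxylate-assisted concerted metalation–deprotonation of the ring B C–H ortho to the ether oxygen (C1') then gives a six-membered palladacycle (Pd, C3, C2, O, C2', C1'). Reductive elimination from this palladacycle forms the C3–C1' bond, so furan ring C closes by contraction of the six-membered metallacycle to the five-membered ring, and AgOAc returns the zerovalent palladium released to divalent palladium. The closest known reactions are the palladium diacetate-catalysed intramolecular dehydrogenative couplings of 4-aryloxycoumarins to coumestans and of diaryl ethers to dibenzofurans, which join the same kind of two C–H carbons across an ether oxygen. No stereocentre is formed. The step needs site selectivity, which the ether tether supplies: only C3 and C1' can sit in one palladacycle, C3' is substituted by the ring A carbon, and palladation at other electron-rich positions (C6 of ring E, C6' of ring B) has no partner in reach and should revert by protonolysis in the acidic medium. The chromene alkene has no allylic hydrogen, so allylic palladation is excluded and only slow acyloxypalladation can compete.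

Step 13
Reactants: 18 5-O-methyl-5'-O-benzylformosanatin D
Product: 19 formosanatin D
Conditions: BCl3 (6 equiv), pentamethylbenzene (5 equiv), CH2Cl2, −78 °C, then 0 °C; aq. work-up
Reagents that add atoms: none
Why: Lewis-acid ether cleavage: BCl3 removes the benzyl group at low temperature with pentamethylbenzene trapping the benzyl cation before it can alkylate the electron-rich rings or the chromene, and on warming the 5-methyl ether, which binds boron in a chelate with the C4 carbonyl, is cleaved in preference to the cyclic ethers of rings A and F.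

**Compound list**

1 | 1-(2,4-dihydroxy-6-methoxyphenyl)ethan-1-one (2',4'-dihydroxy-6'-methoxyacetophenone) | CC(=O)c1c(O)cc(O)cc1OC | starting material
2 | 3-chloro-3-methylbut-1-yne | CC(C)(Cl)C#C | starting material
3 | 1-{2-hydroxy-6-methoxy-4-[(2-methylbut-3-yn-2-yl)oxy]phenyl}ethan-1-one | CC(=O)c1c(O)cc(OC(C)(C)C#C)cc1OC | intermediate
4 | 1-[2,4-dihydroxy-6-methoxy-3-(3-methylbuta-1,2-dien-1-yl)phenyl]ethan-1-one | CC(=O)c1c(O)c(C=C=C(C)C)c(O)cc1OC | intermediate
5 | 1-(5-hydroxy-7-methoxy-2,2-dimethyl-2H-chromen-6-yl)ethan-1-one | CC(=O)c1c(O)c2C=CC(C)(C)Oc2cc1OC | intermediate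
6 | 1-(5-hydroxy-7-methoxy-2,2-dimethyl-3,4-dihydro-2H-chromen-6-yl)ethan-1-one | CC(=O)c1c(O)c2CCC(C)(C)Oc2cc1OC | intermediate
7 | 4-hydroxy-5-methoxy-8,8-dimethyl-9,10-dihydro-2H,8H-pyrano[2,3-f]chromene-2-thione | Oc1cc(=S)oc2c3CCC(C)(C)Oc3cc(OC)c12 | intermediate
8 | 5-methoxy-8,8-dimethyl-2-(methylsulfanyl)-9,10-dihydro-4H,8H-pyrano[2,3-f]chromen-4-one | CSc1cc(=O)c2c(OC)cc3OC(C)(C)CCc3c2o1 | intermediate
9 | 2-(methanesulfonyl)-5-methoxy-8,8-dimethyl-9,10-dihydro-4H,8H-pyrano[2,3-f]chromen-4-one | CS(=O)(=O)c1cc(=O)c2c(OC)cc3OC(C)(C)CCc3c2o1 | intermediate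
10 | 3,4-dihydroxybenzaldehyde | O=Cc1ccc(O)c(O)c1 | starting material
11 | 4-(benzyloxy)-3-hydroxybenzaldehyde | O=Cc1ccc(OCc2ccccc2)c(O)c1 | intermediate
12 | 4-(benzyloxy)-3-[(2-methylbut-3-yn-2-yl)oxy]benzaldehyde | O=Cc1ccc(OCc2ccccc2)c(OC(C)(C)C#C)c1 | intermediate
13 | 4-(benzyloxy)-3-[(2-methylbut-3-yn-2-yl)oxy]phenyl formate | O=COc1ccc(OCc2ccccc2)c(OC(C)(C)C#C)c1 | intermediate
14 | 4-(benzyloxy)-3-[(2-methylbut-3-yn-2-yl)oxy]phenol | Oc1ccc(OCc2ccccc2)c(OC(C)(C)C#C)c1 | intermediate
15 | 2-{4-(benzyloxy)-3-[(2-methylbut-3-yn-2-yl)oxy]phenoxy}-5-methoxy-8,8-dimethyl-9,10-dihydro-4H,8H-pyrano[2,3-f]chromen-4-one | O=c1cc(Oc2ccc(OCc3ccccc3)c(OC(C)(C)C#C)c2)oc2c3CCC(C)(C)Oc3cc(OC)c12 | intermediate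
16 | 2-[4-(benzyloxy)-3-hydroxy-2-(3-methylbuta-1,2-dien-1-yl)phenoxy]-5-methoxy-8,8-dimethyl-9,10-dihydro-4H,8H-pyrano[2,3-f]chromen-4-one | O=c1cc(Oc2ccc(OCc3ccccc3)c(O)c2C=C=C(C)C)oc2c3CCC(C)(C)Oc3cc(OC)c12 | intermediate
17 | 2-{[8-(benzyloxy)-2,2-dimethyl-2H-chromen-5-yl]oxy}-5-methoxy-8,8-dimethyl-9,10-dihydro-4H,8H-pyrano[2,3-f]chromen-4-one | O=c1cc(Oc2ccc(OCc3ccccc3)c3OC(C)(C)C=Cc23)oc2c3CCC(C)(C)Oc3cc(OC)c12 | intermediate
18 | 5-O-methyl-5'-O-benzylformosanatin D (coumaronochromone with furan ring C closed through C2–O–C2' and C3–C1'; OMe on C5, OBn on C5') | O=c1c2c(OC)cc3OC(C)(C)CCc3c2oc2oc3c4C=CC(C)(C)Oc4c(OCc4ccccc4)cc3c12 | intermediate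
19 | formosanatin D | CC1(C)C=Cc2c(c(O)cc3c2oc2oc4c5c(cc(O)c4c(=O)c23)OC(C)(C)CC5)O1 | target

**Count**

Total steps: 13. Longest linear sequence: 10 steps (steps 1 to 6, then 10 to 13); the ring B branch (steps 7 to 9) joins at step 10.

**Steps most likely to fail**

Step 12. Divalent palladium may attack the electron-rich chromene alkene by acyloxypalladation, or palladate the electron-rich rings unproductively and cause oligomerisation, faster than the palladacycle closes. The fallback makes the same bond without an oxidant, from an aryl bromide. It sets out from phenol 14: NBS in MeCN at 0 °C should brominate the carbon ortho to the hydroxyl and para to the propargyl ether oxygen, giving 4-(benzyloxy)-2-bromo-5-[(2-methylbut-3-yn-2-yl)oxy]phenol F1. Displacement of the sulfone of 9 (K2CO3, DMF) should give the 2-(2-bromoaryloxy)chromone F2, and the Claisen rearrangement under the conditions of step 11 the 6-bromochromenyl ether F3. Intramolecular direct arylation (Pd(OAc)2, PCy3·HBF4, K2CO3, DMA, 110 °C) then proceeds by oxidative addition of zerovalent palladium into the C1'–Br bond, palladation of C3 and reductive elimination. It comes back to the route at 18.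

Step 13. The warming needed to cleave the chelated methyl ether may cause hydrochlorination or cationic opening of ring A (and possibly ring F), or demethylation may stay incomplete at temperatures the chromene tolerates. The fallback removes the methyl group before any chromene exists and sets out from 8. BCl3 in CH2Cl2 (−78 to 0 °C) should give the 5-hydroxy-2-(methylsulfanyl)chromone F4, and mCPBA the 5-hydroxy-2-(methanesulfonyl)chromone F5. Displacement with phenol 14 (K2CO3, DMF; the chelated hydroxyl is a poor nucleophile) should give the 5-hydroxy propargyl aryl ether F6, and the Claisen rearrangement the 5-hydroxy chromenyl ether F7. The palladium coupling of step 12 should then give 5'-O-benzylformosanatin D F8. Only the benzyl ether is left, and BCl3 with pentamethylbenzene at −78 °C should cleave it without warming. It comes back to the route at 19.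

Step 2. The [3,3] shift may go with poor site selectivity to the ring carbon next to the methoxy group (giving the linear chromene), or the ring may close through the chelated oxygen. The fallback sets out from 1 and builds the chromene by condensation instead of rearrangement. 3-Methylbut-2-enal with ethylenediammonium diacetate (cat.) in refluxing xylene should attack the ring carbon flanked by the two hydroxyl groups (Knoevenagel-type), and the resulting quinone methide should close by 6π oxa-electrocyclisation on the non-chelated oxygen. It comes back to the route at 5 and makes no compound outside the list (F0).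

**Further compounds**

F1 | step 12 | 4-(benzyloxy)-2-bromo-5-[(2-methylbut-3-yn-2-yl)oxy]phenol | Oc1cc(OC(C)(C)C#C)c(OCc2ccccc2)cc1Br
F2 | step 12 | 2-{4-(benzyloxy)-2-bromo-5-[(2-methylbut-3-yn-2-yl)oxy]phenoxy}-5-methoxy-8,8-dimethyl-9,10-dihydro-4H,8H-pyrano[2,3-f]chromen-4-one | O=c1cc(Oc2cc(OC(C)(C)C#C)c(OCc3ccccc3)cc2Br)oc2c3CCC(C)(C)Oc3cc(OC)c12
F3 | step 12 | 2-{[8-(benzyloxy)-6-bromo-2,2-dimethyl-2H-chromen-5-yl]oxy}-5-methoxy-8,8-dimethyl-9,10-dihydro-4H,8H-pyrano[2,3-f]chromen-4-one | O=c1cc(Oc2c(Br)cc(OCc3ccccc3)c3OC(C)(C)C=Cc23)oc2c3CCC(C)(C)Oc3cc(OC)c12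
F4 | step 13 | 5-hydroxy-8,8-dimethyl-2-(methylsulfanyl)-9,10-dihydro-4H,8H-pyrano[2,3-f]chromen-4-one | CSc1cc(=O)c2c(O)cc3OC(C)(C)CCc3c2o1
F5 | step 13 | 5-hydroxy-2-(methanesulfonyl)-8,8-dimethyl-9,10-dihydro-4H,8H-pyrano[2,3-f]chromen-4-one | CS(=O)(=O)c1cc(=O)c2c(O)cc3OC(C)(C)CCc3c2o1
F6 | step 13 | 2-{4-(benzyloxy)-3-[(2-methylbut-3-yn-2-yl)oxy]phenoxy}-5-hydroxy-8,8-dimethyl-9,10-dihydro-4H,8H-pyrano[2,3-f]chromen-4-one | O=c1cc(Oc2ccc(OCc3ccccc3)c(OC(C)(C)C#C)c2)oc2c3CCC(C)(C)Oc3cc(O)c12
F7 | step 13 | 2-{[8-(benzyloxy)-2,2-dimethyl-2H-chromen-5-yl]oxy}-5-hydroxy-8,8-dimethyl-9,10-dihydro-4H,8H-pyrano[2,3-f]chromen-4-one | O=c1cc(Oc2ccc(OCc3ccccc3)c3OC(C)(C)C=Cc23)oc2c3CCC(C)(C)Oc3cc(O)c12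
F8 | step 13 | 5'-O-benzylformosanatin D | O=c1c2c(O)cc3OC(C)(C)CCc3c2oc2oc3c4C=CC(C)(C)Oc4c(OCc4ccccc4)cc3c12
F0 | step 2 | none | none
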